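The route rests on the C1–C12 bond, which is shared by the six-membered ring (C1, C2, C15, C14, C13, C12) and the twelve-membered ring (C1–C12). The key step exploits the 1,4-relationship of the C13 oxygen and the C1 carboxyl carbon across this bond: a C12 ketone enolate and a C1 ester enolate are joined by oxidation. One operation closes the six-membered ring transannularly, contracts a fourteen-membered ring to the twelve-membered one and sets the C1 and C12 stereocentres. Its precursor is a fourteen-membered (Z,Z)-dienone whose C2 (R) carries a CH(CO2CH2CH2SiMe3)(4-methylpent-3-enyl) arm.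

Key step: step 17

Remark: atoms are numbered C1 (quaternary carboxyl-bearing carbon), C2–C12 (rest of the twelve-membered ring, alkenes C4=C5 and C8=C9), C13 (epoxide carbon), C14 and C15 (CH2 groups back to C2) and C16 (side-chain CH2 on C1). The carboxyl group is carried as its 2-(trimethylsilyl)ethyl ester, because a methyl ester on this doubly flanked quaternary carbon could only be cleaved under conditions that endanger the spiro-epoxide. Wherever C1 is stereogenic between step 6 and step 16 it is an epimer mixture and is drawn without a descriptor.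

Step 1
Reactants: 1 1,3-dithiane; 2 2-(2-bromoethyl)-1,3-dioxolane
Product: 3 2-[2-(1,3-dioxolan-2-yl)ethyl]-1,3-dithiane
Conditions: n-BuLi, THF, −30 °C; then 2, −78 °C → rt
Reagents that add atoms: none
Why: Corey–Seebach alkylation: the lithiated dithiane displaces the primary bromide by SN2, which installs the future C13 as a masked carbonyl together with C14, C15 and the future C2 as an acetal carbon.

Step 2
Reactants: 3 2-[2-(1,3-dioxolan-2-yl)ethyl]-1,3-dithiane; 4 allyl bromide
Product: 5 2-allyl-2-[2-(1,3-dioxolan-2-yl)ethyl]-1,3-dithiane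
Conditions: n-BuLi, THF, −20 °C; then 4, −78 → 0 °C
Reagents that add atoms: none
Why: A second Corey–Seebach alkylation with the highly reactive allyl bromide adds C12, C11 and C10 as the terminal alkene that is hydroborated in step 15.

Step 3
Reactants: 5 2-allyl-2-[2-(1,3-dioxolan-2-yl)ethyl]-1,3-dithiane
Product: 6 3-(2-allyl-1,3-dithian-2-yl)propanal
Conditions: 1 M HCl, THF, rt
Reagents that add atoms: water, O
Why: Acid hydrolysis cleaves the O,O-acetal to the C2 aldehyde, whereas the S,S-acetal needs thiophilic activation and stays intact.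

Step 4
Reactants: 6 3-(2-allyl-1,3-dithian-2-yl)propanal; 7 (triphenylphosphoranylidene)acetaldehyde
Product: 8 (E)-5-(2-allyl-1,3-dithian-2-yl)pent-2-enal
Conditions: toluene, 80 °C
Reagents that add atoms: none
Why: Wittig reaction of the stabilised formylmethylene ylide should give the (E)-enal C2=C3–C4HO, the acceptor for step 6.

Step 5
Reactants: 9 methyl 3-chloro-3-oxopropanoate
Product: 10 methyl 2-(trimethylsilyl)ethyl malonate
Conditions: Me3SiCH2CH2OH, pyridine, CH2Cl2, 0 °C → rt
Reagents that add atoms: 2-(trimethylsilyl)ethanol, C[Si](C)(C)CCO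
Why: Acylation of the alcohol by the acid chloride gives a mixed malonate whose methyl ester is removed selectively in step 8 and whose silylethyl ester becomes the fluoride-labile C1 ester.

Step 6
Reactants: 8 (E)-5-(2-allyl-1,3-dithian-2-yl)pent-2-enal; 10 methyl 2-(trimethylsilyl)ethyl malonate
Product: 11 methyl 2-(trimethylsilyl)ethyl 2-[(3R)-1-(2-allyl-1,3-dithian-2-yl)-5-oxopentan-3-yl]malonate
Conditions: (S)-2-{bis[3,5-bis(trifluoromethyl)phenyl](trimethylsilyloxy)methyl}pyrrolidine (10 mol%), EtOH, 0 °C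
Reagents that add atoms: none
Why: Iminium-catalysed Michael addition: the bulky group of the (S)-diarylprolinol silyl ether shields one face of the E-iminium ion of 8, so malonate should add to C2 from the open face and set C2 as R.

Step 7
Reactants: 11 methyl 2-(trimethylsilyl)ethyl 2-[(3R)-1-(2-allyl-1,3-dithian-2-yl)-5-oxopentan-3-yl]malonate
Product: 12 methyl 2-(trimethylsilyl)ethyl 2-[(2R)-4-(2-allyl-1,3-dithian-2-yl)-1-(1,3-dioxolan-2-yl)butan-2-yl]malonate
Conditions: Me3SiOCH2CH2OSiMe3, Me3SiOSO2CF3 (cat.), CH2Cl2, −78 °C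
Reagents that add atoms: 1,2-bis(trimethylsilyloxy)ethane, C[Si](C)(C)OCCO[Si](C)(C)C
Why: Acetalisation at low temperature protects the C4 aldehyde from the hot Krapcho medium of step 8 and from the enolate chemistry of step 9 (which also blocks retro-Michael loss of C2).

Step 8
Reactants: 12 methyl 2-(trimethylsilyl)ethyl 2-[(2R)-4-(2-allyl-1,3-dithian-2-yl)-1-(1,3-dioxolan-2-yl)butan-2-yl]malonate
Product: 13 2-(trimethylsilyl)ethyl (3R)-5-(2-allyl-1,3-dithian-2-yl)-3-(1,3-dioxolan-2-ylmethyl)pentanoate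
Conditions: LiCl, H2O, DMSO, 140 °C
Reagents that add atoms: none
Why: Krapcho decarboxylation: chloride attacks the methyl group by SN2 much faster than the silylethyl CH2, and the carboxylate loses CO2, leaving C1 as the CH2 of the mono-ester.

Step 9
Reactants: 13 2-(trimethylsilyl)ethyl (3R)-5-(2-allyl-1,3-dithian-2-yl)-3-(1,3-dioxolan-2-ylmethyl)pentanoate; 14 5-bromo-2-methylpent-2-ene
Product: 15 2-(trimethylsilyl)ethyl 2-[(2R)-4-(2-allyl-1,3-dithian-2-yl)-1-(1,3-dioxolan-2-yl)butan-2-yl]-6-methylhept-5-enoate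
Conditions: LiN(iPr)2, THF, −78 °C; then 14, DMPU, −78 → 0 °C
Reagents that add atoms: none
Why: Ester enolate alkylation with the primary bromide attaches the C16–C20 chain; the new C1 centre forms without control, which is harmless because C1 is planarised again in step 17.

Step 10
Reactants: 15 2-(trimethylsilyl)ethyl 2-[(2R)-4-(2-allyl-1,3-dithian-2-yl)-1-(1,3-dioxolan-2-yl)butan-2-yl]-6-methylhept-5-enoate
Product: 16 2-(trimethylsilyl)ethyl 2-[(3R)-1-(2-allyl-1,3-dithian-2-yl)-5-oxopentan-3-yl]-6-methylhept-5-enoate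
Conditions: 1 M HCl, THF, rt
Reagents that add atoms: water, O
Why: Mild acid hydrolysis of the dioxolane frees the C4 aldehyde; the thioketal, the silylethyl ester and the trisubstituted alkene tolerate dilute acid at room temperature.

Step 11
Reactants: 16 2-(trimethylsilyl)ethyl 2-[(3R)-1-(2-allyl-1,3-dithian-2-yl)-5-oxopentan-3-yl]-6-methylhept-5-enoate
Product: 17 2-(trimethylsilyl)ethyl 2-[(3R,5Z)-1-(2-allyl-1,3-dithian-2-yl)-6-iodohept-5-en-3-yl]-6-methylhept-5-enoate
Conditions: EtPPh3+ I−, n-BuLi, THF, rt; iodine, −78 °C; NaN(SiMe3)2, −20 °C; then 16, −78 °C → rt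
Reagents that add atoms: ethyltriphenylphosphonium iodide, CC[P+](c1ccccc1)(c1ccccc1)c1ccccc1.[I-]; iodine, [I][I]
Why: Stork–Zhao olefination: the non-stabilised α-iodo ylide Ph3P=C(I)CH3, prepared in the flask by iodination of the ethylidene ylide and a second deprotonation, reacts with the C4 aldehyde through the cis-oxaphosphetane, which should give the (Z)-iodoalkene with iodine cis to C3, so that the later coupling places C6 cis to C3.

Step 12
Reactants: 17 2-(trimethylsilyl)ethyl 2-[(3R,5Z)-1-(2-allyl-1,3-dithian-2-yl)-6-iodohept-5-en-3-yl]-6-methylhept-5-enoate; 18 3,3-diethoxyprop-1-ene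
Product: 20 2-(trimethylsilyl)ethyl 2-[(3R,5Z)-1-(2-allyl-1,3-dithian-2-yl)-9,9-diethoxy-6-methylnon-5-en-3-yl]-6-methylhept-5-enoate, via B-(3,3-diethoxypropyl)-9-borabicyclo[3.3.1]nonane 19 (not isolated)
Conditions: 18, 9-BBN-H, THF, rt; then 17, Pd(dppf)Cl2 (dppf = 1,1′-bis(diphenylphosphino)ferrocene), AsPh3, Cs2CO3, DMF/H2O, rt
Reagents that add atoms: none
Why: B-alkyl Suzuki–Miyaura coupling replaces iodine by C6 with retention at the alkenyl carbon, giving the Z-trisubstituted C4=C5 alkene; the borane is preformed so that no B–H is left to touch the allyl group of 17.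

Step 13
Reactants: 20 2-(trimethylsilyl)ethyl 2-[(3R,5Z)-1-(2-allyl-1,3-dithian-2-yl)-9,9-diethoxy-6-methylnon-5-en-3-yl]-6-methylhept-5-enoate
Product: 21 2-(trimethylsilyl)ethyl 2-[(3R,5Z)-1-(2-allyl-1,3-dithian-2-yl)-6-methyl-9-oxonon-5-en-3-yl]-6-methylhept-5-enoate
Conditions: 1 M HCl, THF, rt
Reagents that add atoms: water, O
Why: Hydrolysis of the acyclic acetal gives the C8 aldehyde, which is γ,δ-unsaturated and therefore not prone to double-bond migration.

Step 14
Reactants: 21 2-(trimethylsilyl)ethyl 2-[(3R,5Z)-1-(2-allyl-1,3-dithian-2-yl)-6-methyl-9-oxonon-5-en-3-yl]-6-methylhept-5-enoate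
Product: 22 2-(trimethylsilyl)ethyl 2-[(3R,5Z,9Z)-1-(2-allyl-1,3-dithian-2-yl)-10-iodo-6-methylundeca-5,9-dien-3-yl]-6-methylhept-5-enoate
Conditions: EtPPh3+ I−, n-BuLi, THF, rt; iodine, −78 °C; NaN(SiMe3)2, −20 °C; then 21, −78 °C → rt
Reagents that add atoms: ethyltriphenylphosphonium iodide, CC[P+](c1ccccc1)(c1ccccc1)c1ccccc1.[I-]; iodine, [I][I]
Why: A second Stork–Zhao olefination with a freshly prepared batch of the α-iodo ylide should give the (Z)-iodoalkene at C8=C9 with iodine cis to C7, which fixes the geometry of the second ring alkene before ring closure.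

Step 15
Reactants: 22 2-(trimethylsilyl)ethyl 2-[(3R,5Z,9Z)-1-(2-allyl-1,3-dithian-2-yl)-10-iodo-6-methylundeca-5,9-dien-3-yl]-6-methylhept-5-enoate
Product: 24 2-(trimethylsilyl)ethyl 2-[(1R,3Z,7Z)-4,8-dimethyl-12,12-(propane-1,3-diyldisulfanediyl)cyclotetradeca-3,7-dien-1-yl]-6-methylhept-5-enoate, via C10 B-alkyl-9-borabicyclo[3.3.1]nonane 23 (not isolated)
Conditions: 9-BBN-H, THF, rt; then slow addition to Pd(dppf)Cl2, AsPh3, Cs2CO3, DMF/THF/H2O, 50 °C, 1 mM
Reagents that add atoms: none
Why: 9-BBN-H hydroborates only the monosubstituted allyl alkene, and the intramolecular B-alkyl Suzuki–Miyaura coupling under high dilution forms C9–C10 with retention of the Z geometry, closing the fourteen-membered ring.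

Step 16
Reactants: 24 2-(trimethylsilyl)ethyl 2-[(1R,3Z,7Z)-4,8-dimethyl-12,12-(propane-1,3-diyldisulfanediyl)cyclotetradeca-3,7-dien-1-yl]-6-methylhept-5-enoate
Product: 25 2-(trimethylsilyl)ethyl 2-[(1R,3Z,7Z)-4,8-dimethyl-12-oxocyclotetradeca-3,7-dien-1-yl]-6-methylhept-5-enoate
Conditions: MeI, CaCO3, MeCN/H2O, 45 °C
Reagents that add atoms: water, O
Why: S-Methylation turns the thioketal into a leaving group and buffered hydrolysis releases the C13 ketone under near-neutral conditions that leave the three alkenes and the ester untouched.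

Step 17
Reactants: 25 2-(trimethylsilyl)ethyl 2-[(1R,3Z,7Z)-4,8-dimethyl-12-oxocyclotetradeca-3,7-dien-1-yl]-6-methylhept-5-enoate
Product: 27 2-(trimethylsilyl)ethyl (3Z,7Z)-4,8-dimethyl-15-(4-methylpent-3-en-1-yl)-12-oxobicyclo[9.3.1]pentadeca-3,7-diene-15-carboxylate (route numbering: CO2R on C1 cis to C3; C11 on C12 trans to C3; C13 ketone), via dilithium C1/C12 bis-enolate 26 (not isolated)
Conditions: LiN(iPr)2 (2.3 equiv), THF, −78 → −40 °C; then Fe(acac)3 (2.2 equiv), −78 °C → rt
Reagents that add atoms: none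
Why: Two equivalents of LiN(iPr)2 turn 25 into the bis-enolate 26 (ester enolate at C1, ketone enolate at C12=C13); Fe(acac)3 (trivalent iron) takes one electron from the more electron-rich ester enolate, the C1 radical is captured by C12 of the ketone enolate, and a second one-electron oxidation of the resulting ketyl gives the 1,4-dicarbonyl while each iron ends divalent. The closest known reaction type is the intramolecular oxidative heterocoupling of a ketone enolate with an ester or malonate enolate by Fe(acac)3 or Cu(2-ethylhexanoate)2, which gives cyclic 1,4-dicarbonyls with quaternary carbons. The six-membered ring C1–C2–C15–C14–C13–C12 closes across the macrocycle in a 6-endo-trig mode with respect to the C12=C13 enolate (6-exo-trig with respect to the ester enolate), and the same bond turns the fourteen-membered ring into the twelve-membered one. C1 is controlled by the C2 stereocentre, which places the C3 branch equatorial in a chair-like closure, together with the lithium bridge between the two enolate oxygens, which holds the carboxyl carbon synclinal to C13–O (axial) and thus cis to C3 with the C16 chain trans; C12 is controlled by the geometry of the ring enolate (C11 syn to C14 ends axial, trans to C3) and, being α to the C13 ketone, stays correctable by base equilibration. The step needs the C12 enolate and not the C14 enolate (which could only close a cyclobutane and is returned as 25 for recycling) and the bridged instead of the open rotamer about C2–C1; the first is not secured by the substrate and limits conversion per pass, the second is favoured by the contact bis-enolate in THF without polar cosolvent.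

Step 18
Reactants: 27 2-(trimethylsilyl)ethyl (3Z,7Z)-4,8-dimethyl-15-(4-methylpent-3-en-1-yl)-12-oxobicyclo[9.3.1]pentadeca-3,7-diene-15-carboxylate
Product: 28 2-(trimethylsilyl)ethyl (3Z,7Z)-4,8-dimethyl-15-(4-methylpent-3-en-1-yl)spiro[bicyclo[9.3.1]pentadeca-3,7-diene-12,2′-oxirane]-15-carboxylate (epoxide CH2 trans to C11 and oxygen cis to C11)
Conditions: Me3S+ I−, KN(SiMe3)2, THF, −10 °C; then 27, −10 → 0 °C
Reagents that add atoms: trimethylsulfonium iodide, C[S+](C)C.[I-]
Why: Corey–Chaykovsky reaction: the sulfonium ylide should add irreversibly to the C13 carbonyl from the face opposite the C11 branch on C12 and the C16 chain on C1, and 3-exo-tet closure of the betaine with loss of Me2S leaves the new CH2 trans to C11 and the oxygen cis to it.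

Step 19
Reactants: 28 2-(trimethylsilyl)ethyl (3Z,7Z)-4,8-dimethyl-15-(4-methylpent-3-en-1-yl)spiro[bicyclo[9.3.1]pentadeca-3,7-diene-12,2′-oxirane]-15-carboxylate
Product: 29 (3Z,7Z)-4,8-dimethyl-15-(4-methylpent-3-en-1-yl)spiro[bicyclo[9.3.1]pentadeca-3,7-diene-12,2′-oxirane]-15-carboxylic acid (CNP0116395.1)
Conditions: Bu4NF, THF, 0 °C → rt; cold aqueous NH4Cl work-up
Reagents that add atoms: none
Why: Fluoride attacks silicon and the ester fragments to carboxylate, ethene and Me3SiF, so the hindered C1 carbonyl is never attacked and the spiro-epoxide and the alkenes are left alone; the mild work-up avoids acid-promoted opening of the epoxide.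

Compound list

1 | 1,3-dithiane | C1CSCSC1 | starting material
2 | 2-(2-bromoethyl)-1,3-dioxolane | BrCCC1OCCO1 | starting material
3 | 2-[2-(1,3-dioxolan-2-yl)ethyl]-1,3-dithiane | C1CSC(CCC2OCCO2)SC1 | intermediate
4 | allyl bromide | C=CCBr | starting material
5 | 2-allyl-2-[2-(1,3-dioxolan-2-yl)ethyl]-1,3-dithiane | C=CCC1(CCC2OCCO2)SCCCS1 | intermediate
6 | 3-(2-allyl-1,3-dithian-2-yl)propanal | C=CCC1(CCC=O)SCCCS1 | intermediate
7 | (triphenylphosphoranylidene)acetaldehyde | O=CC=P(c1ccccc1)(c1ccccc1)c1ccccc1 | starting material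
8 | (E)-5-(2-allyl-1,3-dithian-2-yl)pent-2-enal | C=CCC1(CC/C=C/C=O)SCCCS1 | intermediate
9 | methyl 3-chloro-3-oxopropanoate | COC(=O)CC(Cl)=O | starting material
10 | methyl 2-(trimethylsilyl)ethyl malonate | COC(=O)CC(=O)OCC[Si](C)(C)C | intermediate
11 | methyl 2-(trimethylsilyl)ethyl 2-[(3R)-1-(2-allyl-1,3-dithian-2-yl)-5-oxopentan-3-yl]malonate (C2 R; C1 epimers) | COC(=O)C(C(=O)OCC[Si](C)(C)C)[C@H](CCC1(CC=C)SCCCS1)CC=O | intermediate
12 | methyl 2-(trimethylsilyl)ethyl 2-[(2R)-4-(2-allyl-1,3-dithian-2-yl)-1-(1,3-dioxolan-2-yl)butan-2-yl]malonate (C1 epimers) | COC(=O)C(C(=O)OCC[Si](C)(C)C)[C@H](CCC1(CC=C)SCCCS1)CC1OCCO1 | intermediate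
13 | 2-(trimethylsilyl)ethyl (3R)-5-(2-allyl-1,3-dithian-2-yl)-3-(1,3-dioxolan-2-ylmethyl)pentanoate | C[Si](C)(C)CCOC(=O)C[C@H](CCC1(CC=C)SCCCS1)CC1OCCO1 | intermediate
14 | 5-bromo-2-methylpent-2-ene | CC(C)=CCCBr | starting material
15 | 2-(trimethylsilyl)ethyl 2-[(2R)-4-(2-allyl-1,3-dithian-2-yl)-1-(1,3-dioxolan-2-yl)butan-2-yl]-6-methylhept-5-enoate (C1 epimers) | CC(C)=CCCC(C(=O)OCC[Si](C)(C)C)[C@H](CCC1(CC=C)SCCCS1)CC1OCCO1 | intermediate
16 | 2-(trimethylsilyl)ethyl 2-[(3R)-1-(2-allyl-1,3-dithian-2-yl)-5-oxopentan-3-yl]-6-methylhept-5-enoate (C1 epimers) | CC(C)=CCCC(C(=O)OCC[Si](C)(C)C)[C@H](CCC1(CC=C)SCCCS1)CC=O | intermediate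
17 | 2-(trimethylsilyl)ethyl 2-[(3R,5Z)-1-(2-allyl-1,3-dithian-2-yl)-6-iodohept-5-en-3-yl]-6-methylhept-5-enoate (C1 epimers) | CC(C)=CCCC(C(=O)OCC[Si](C)(C)C)[C@H](CCC1(CC=C)SCCCS1)C/C=C(/C)I | intermediate
18 | 3,3-diethoxyprop-1-ene (acrolein diethyl acetal) | C=CC(OCC)OCC | starting material
19 | B-(3,3-diethoxypropyl)-9-borabicyclo[3.3.1]nonane | CCOC(CCB1C2CCCC1CCC2)OCC | intermediate
20 | 2-(trimethylsilyl)ethyl 2-[(3R,5Z)-1-(2-allyl-1,3-dithian-2-yl)-9,9-diethoxy-6-methylnon-5-en-3-yl]-6-methylhept-5-enoate (C1 epimers) | CC(C)=CCCC(C(=O)OCC[Si](C)(C)C)[C@H](CCC1(CC=C)SCCCS1)C/C=C(/C)CCC(OCC)OCC | intermediate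
21 | 2-(trimethylsilyl)ethyl 2-[(3R,5Z)-1-(2-allyl-1,3-dithian-2-yl)-6-methyl-9-oxonon-5-en-3-yl]-6-methylhept-5-enoate (C1 epimers) | CC(C)=CCCC(C(=O)OCC[Si](C)(C)C)[C@H](CCC1(CC=C)SCCCS1)C/C=C(/C)CCC=O | intermediate
22 | 2-(trimethylsilyl)ethyl 2-[(3R,5Z,9Z)-1-(2-allyl-1,3-dithian-2-yl)-10-iodo-6-methylundeca-5,9-dien-3-yl]-6-methylhept-5-enoate (C1 epimers) | CC(C)=CCCC(C(=O)OCC[Si](C)(C)C)[C@H](CCC1(CC=C)SCCCS1)C/C=C(/C)CC/C=C(/C)I | intermediate
23 | C10 B-alkyl-9-borabicyclo[3.3.1]nonane from 22 (boron on the terminal carbon of the former allyl group) | CC(C)=CCCC(C(=O)OCC[Si](C)(C)C)[C@H](CCC1(CCCB2C3CCCC2CCC3)SCCCS1)C/C=C(/C)CC/C=C(/C)I | intermediate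
24 | 2-(trimethylsilyl)ethyl 2-[(1R,3Z,7Z)-4,8-dimethyl-12,12-(propane-1,3-diyldisulfanediyl)cyclotetradeca-3,7-dien-1-yl]-6-methylhept-5-enoate (C13 as 1,3-dithiane; C1 epimers) | CC(C)=CCCC(C(=O)OCC[Si](C)(C)C)[C@H]1C/C=C(/C)CC/C=C(/C)CCCC2(CC1)SCCCS2 | intermediate
25 | 2-(trimethylsilyl)ethyl 2-[(1R,3Z,7Z)-4,8-dimethyl-12-oxocyclotetradeca-3,7-dien-1-yl]-6-methylhept-5-enoate (key-step precursor; C1 epimers) | CC(C)=CCCC(C(=O)OCC[Si](C)(C)C)[C@H]1C/C=C(/C)CC/C=C(/C)CCCC(=O)CC1 | intermediate
26 | dilithium C1/C12 bis-enolate of 25 | CC(C)=CCCC(=C(O[Li])OCC[Si](C)(C)C)[C@H]1C/C=C(/C)CC/C=C(/C)CCC=C(O[Li])CC1 | intermediate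
27 | 2-(trimethylsilyl)ethyl (3Z,7Z)-4,8-dimethyl-15-(4-methylpent-3-en-1-yl)-12-oxobicyclo[9.3.1]pentadeca-3,7-diene-15-carboxylate (key-step product; CO2R cis to C3, C11 trans to C3) | CC(C)=CCC[C@]1(C(=O)OCC[Si](C)(C)C)[C@H]2C/C=C(/C)CC/C=C(/C)CC[C@H]1C(=O)CC2 | intermediate
28 | 2-(trimethylsilyl)ethyl (3Z,7Z)-4,8-dimethyl-15-(4-methylpent-3-en-1-yl)spiro[bicyclo[9.3.1]pentadeca-3,7-diene-12,2′-oxirane]-15-carboxylate (epoxide CH2 trans to C11) | CC(C)=CCC[C@]1(C(=O)OCC[Si](C)(C)C)[C@H]2C/C=C(/C)CC/C=C(/C)CC[C@H]1[C@@]1(CC2)CO1 | intermediate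
29 | (3Z,7Z)-4,8-dimethyl-15-(4-methylpent-3-en-1-yl)spiro[bicyclo[9.3.1]pentadeca-3,7-diene-12,2′-oxirane]-15-carboxylic acid (CNP0116395.1) | CC(C)=CCC[C@]1(C(=O)O)[C@H]2C/C=C(/C)CC/C=C(/C)CC[C@H]1[C@@]1(CC2)CO1 | target

Total step count: 19. Longest linear sequence: 18 (steps 1–4 and 6–19; step 5 is a one-step side branch).

The three steps most likely to fail

Step 17. Deprotonation on the two sides of the C13 ketone is not selective, so part of the material forms the C14 enolate, which cannot ring-close and is consumed unproductively or returned as 25. In addition, bond formation through the open rotamer about C2–C1 (carboxyl carbon anti to C13–O) would give the C1 epimer, which no later step can repair. The fallback sets out from 25 and returns at 27. The bis-enolate 26 is formed as before but trapped with iPr2SiCl2 to give the cyclic diisopropylsilylene bis-enol ether F1, in which a covalent O–Si–O bridge holds the ketene-acetal carbon C1 next to the C12=C13 enol ether. Oxidation with (NH4)2Ce(NO3)6 (tetravalent cerium) and NaHCO3 in MeCN at −10 °C then forms C1–C12 inside this tether, and hydrolytic loss of the silylene gives 27. The closed arrangement needed for CO2R cis to C3 then no longer depends on enolate aggregation, and the silylene derived from the C14 enolate is hydrolysed back to 25.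

Step 15. At the dilution needed for ring closure the alkylborane may oligomerise or lose boron by protodeboronation or β-hydride elimination, and the thioketal sulfur atoms may slow the palladium cycle. The fallback sets out from 22 and returns at 24. Hydroboration as before, followed by oxidation with Me3NO, gives the primary alcohol F2, and PPh3, iodine and imidazole convert it into the primary iodide F3. Zn dust with LiCl inserts into the C(sp3)–I bond only and gives the alkylzinc iodide F4. Pd(OAc)2 with 2-dicyclohexylphosphino-2′,6′-dimethoxybiphenyl under slow addition then closes C9–C10 by Negishi coupling with retention of the Z geometry and gives 24.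

Step 18. The basic ylide may enolise the hindered, α-branched ketone instead of adding (returning ketone and scrambling C12), or may discriminate poorly between the two faces of C13. The fallback sets out from 27 and returns at 28. The non-basic organocerium reagent made from ClMgCH2SiMe2(OiPr) and CeCl3 adds to C13 under steric approach control and gives the β-hydroxysilane F5. Tamao–Fleming oxidation (KF, KHCO3, H2O2, THF/MeOH) gives the diol F6, a stage at which C13 epimers can be separated. Selective sulfonylation of the primary hydroxyl (TsCl, Et3N, 4-(dimethylamino)pyridine) gives the tosylate F7, and K2CO3 in MeOH closes the epoxide with retention at C13 to give 28.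

Further compounds

F1 | step 17 | cyclic diisopropylsilylene bis-enol ether of 25 (O–Si–O bridge between the C13 enol oxygen and the ester enol oxygen) | CC(C)=CCCC1=C(OCC[Si](C)(C)C)O[Si](C(C)C)(C(C)C)OC2=CCC/C(C)=C\CC/C(C)=C\C[C@H]1CC2
F2 | step 15 | 2-(trimethylsilyl)ethyl 2-[(3R,5Z,9Z)-1-[2-(3-hydroxypropyl)-1,3-dithian-2-yl]-10-iodo-6-methylundeca-5,9-dien-3-yl]-6-methylhept-5-enoate | CC(C)=CCCC(C(=O)OCC[Si](C)(C)C)[C@H](CCC1(CCCO)SCCCS1)C/C=C(/C)CC/C=C(/C)I
F3 | step 15 | 2-(trimethylsilyl)ethyl 2-[(3R,5Z,9Z)-10-iodo-1-[2-(3-iodopropyl)-1,3-dithian-2-yl]-6-methylundeca-5,9-dien-3-yl]-6-methylhept-5-enoate | CC(C)=CCCC(C(=O)OCC[Si](C)(C)C)[C@H](CCC1(CCCI)SCCCS1)C/C=C(/C)CC/C=C(/C)I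
F4 | step 15 | alkylzinc iodide from F3 (zinc on C10) | CC(C)=CCCC(C(=O)OCC[Si](C)(C)C)[C@H](CCC1(CCC[Zn]I)SCCCS1)C/C=C(/C)CC/C=C(/C)I
F5 | step 18 | C13 tertiary alcohol of 27 bearing CH2SiMe2(OiPr) (CH2 trans to C11) | CC(C)=CCC[C@]1(C(=O)OCC[Si](C)(C)C)[C@H]2C/C=C(/C)CC/C=C(/C)CC[C@H]1[C@@](O)(CC2)C[Si](C)(C)OC(C)C
F6 | step 18 | C13 diol (tertiary hydroxyl on C13 and CH2OH) | CC(C)=CCC[C@]1(C(=O)OCC[Si](C)(C)C)[C@H]2C/C=C(/C)CC/C=C(/C)CC[C@H]1[C@@](O)(CC2)CO
F7 | step 18 | primary 4-methylbenzenesulfonate of F6 | CC(C)=CCC[C@]1(C(=O)OCC[Si](C)(C)C)[C@H]2C/C=C(/C)CC/C=C(/C)CC[C@H]1[C@@](O)(CC2)COS(=O)(=O)c1ccc(C)cc1
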